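**Strategy.** The target is the ether of two 3-farnesyl-4-hydroxycoumarins. The route rests on cutting the sp3–sp2 bond C9'–C10' of the ether-linked chain (numbered C1' at its coumarin CH2 to C12' at the OCH2), next to the Z-trisubstituted C10'=C11' alkene. One B-alkyl Suzuki–Miyaura coupling, run last and without protecting groups, joins the two complete halves. Its precursors are the upper (S)-configured half carrying a (Z)-3-iodo-2-methylallyl ether, and the lower coumarin whose chain ends in a C6'=C7'–C8'=C9' diene, hydroborated at C9' by 9-BBN. The step exploits the homoallylic position of C9' and transfers the Z geometry stereospecifically. Both 4-hydroxybenzopyranone rings are carried as free enols.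

Key step: step 12

Numbering used below: upper chain C1–C12 from its coumarin CH2, C5 being the stereocentre; ether-linked lower chain C1'–C12' as above.

Assumption 1: geranial (the 2E isomer of citral) is purchased isomerically pure.

Assumption 2: the (R,R)-bisphosphoramide/SiCl4 system is taken to deliver silyl ketene acetals to the Re face of aldehydes, so the (S,S)-antipode is specified for the Si-face attack that gives the 5S alcohol; if the sense is opposite, the antipode is used.

Step 1
Reactants: 1 geranyl acetate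
Product: 3 (2E,6E)-3,7-dimethyl-8-oxoocta-2,6-dien-1-yl acetate, via allylic alcohol 2 (not isolated)
Conditions: SeO2 (0.4 equiv), t-BuOOH (70% aq., 3 equiv), salicylic acid (0.1 equiv), CH2Cl2, rt; crude mixture, then MnO2, CH2Cl2, rt
Reagents that add atoms: tert-butyl hydroperoxide, CC(C)(C)OO (terminal oxidant; the oxygen is passed on by catalytic SeO2, O=[Se]=O)
Why: The SeO2/t-BuOOH allylic oxidation (ene reaction then [2,3]-sigmatropic shift) attacks the E-methyl group of the distal, more electron-rich trisubstituted alkene, the proximal one being deactivated by the allylic acetate, and MnO2 converges alcohol and aldehyde to the E-enal.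

Step 2
Reactants: 3 (2E,6E)-3,7-dimethyl-8-oxoocta-2,6-dien-1-yl acetate
Product: 4 (2E,6E)-3,7-dimethylnona-2,6,8-trien-1-yl acetate
Conditions: Ph3PCH3Br (1.1 equiv), KHMDS (1.05 equiv), THF, 0 °C; then 3, −78 °C to 0 °C
Reagents that add atoms: methyltriphenylphosphonium bromide, C[P+](c1ccccc1)(c1ccccc1)c1ccccc1.[Br-]
Why: Wittig methylenation of the enal by the unstabilised ylide at low temperature is much faster than attack on the acetate and installs the terminal vinyl carbon (the later C9') without touching the E-alkenes.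

Step 3
Reactants: 4 (2E,6E)-3,7-dimethylnona-2,6,8-trien-1-yl acetate; 5 4-hydroxycoumarin
Product: 6 4-hydroxy-3-[(2E,6E)-3,7-dimethylnona-2,6,8-trien-1-yl]-2H-chromen-2-one
Conditions: Pd(PPh3)4 (5 mol%), 5 (1.5 equiv), THF, 40 °C
Reagents that add atoms: none
Why: Tsuji–Trost allylation, in which zerovalent palladium ionises the allylic acetate to an η3-allyl complex, the liberated acetate deprotonates the acidic enol, and the soft C3 carbon attacks the unhindered CH2 terminus with retention of the E-alkene, any O-allyl isomer being re-ionised and funnelled to the C-allyl product.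

Step 4
Reactants: 7 methyl 3-methylbut-2-enoate
Product: 9 tert-butyl[(1-methoxy-3-methylbuta-1,3-dien-1-yl)oxy]dimethylsilane, via lithium dienolate 8 (not isolated)
Conditions: LDA (1.1 equiv), THF, −78 °C; then TBSCl, DMPU, −78 °C to rt
Reagents that add atoms: tert-butylchlorodimethylsilane (TBSCl), CC(C)(C)[Si](C)(C)Cl
Why: Kinetic γ-deprotonation of the senecioate gives the cross-conjugated lithium dienolate, which is silylated on oxygen to the silyl dienol ether required for a vinylogous Mukaiyama aldol addition.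

Step 5
Reactants: 9 tert-butyl[(1-methoxy-3-methylbuta-1,3-dien-1-yl)oxy]dimethylsilane; 10 geranial
Product: 11 methyl (2E,5S,6E)-5-hydroxy-3,7,11-trimethyldodeca-2,6,10-trienoate
Conditions: SiCl4 (1.1 equiv), (S,S)-bisphosphoramide [pentane-1,5-diyl-linked bis(N,N'-dimethyl-1,1'-binaphthyl-2,2'-diamine phosphoramide)] (5 mol%), i-Pr2NEt (10 mol%), CH2Cl2, −78 °C; sat. aq. NaHCO3
Reagents that add atoms: none
Why: In this catalytic enantioselective vinylogous Mukaiyama aldol addition the phosphoramide-bound trichlorosilyl cation activates the enal for 1,2-addition, the dienolate reacts through its unhindered γ-carbon to give the E-enoate, and the chiral catalyst exposes the Si face of the aldehyde so that C5 should be formed with S configuration (catalyst control).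

Step 6
Reactants: 11 methyl (2E,5S,6E)-5-hydroxy-3,7,11-trimethyldodeca-2,6,10-trienoate
Product: 12 (2E,5S,6E)-3,7,11-trimethyldodeca-2,6,10-triene-1,5-diol
Conditions: DIBAL-H (3.5 equiv), CH2Cl2, −78 °C; aq. Rochelle salt
Reagents that add atoms: none
Why: DIBAL-H effects clean 1,2-reduction of the α,β-unsaturated ester to the E-allylic alcohol at low temperature without affecting the isolated alkenes or the carbinol stereocentre.

Step 7
Reactants: 12 (2E,5S,6E)-3,7,11-trimethyldodeca-2,6,10-triene-1,5-diol
Product: 13 (2E,5S,6E)-5-hydroxy-3,7,11-trimethyldodeca-2,6,10-trien-1-yl methyl carbonate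
Conditions: ClCO2Me (1.05 equiv), pyridine, CH2Cl2, −30 °C
Reagents that add atoms: methyl chloroformate, COC(=O)Cl
Why: Acylation with one equivalent of chloroformate at low temperature should select the unhindered primary allylic hydroxyl over the secondary allylic one, which is flanked by two branches.

Step 8
Reactants: 13 (2E,5S,6E)-5-hydroxy-3,7,11-trimethyldodeca-2,6,10-trien-1-yl methyl carbonate; 5 4-hydroxycoumarin
Product: 14 4-hydroxy-3-[(2E,5S,6E)-5-hydroxy-3,7,11-trimethyldodeca-2,6,10-trien-1-yl]-2H-chromen-2-one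
Conditions: Pd(PPh3)4 (5 mol%), 5 (1.5 equiv), THF, rt
Reagents that add atoms: none
Why: In this decarboxylative Tsuji–Trost allylation, ionisation of the primary allylic carbonate gives the η3-allyl complex and methoxide, which deprotonates the enol, and C3 attacks the CH2 terminus, while the unactivated secondary allylic alcohol is not ionised and C5 keeps its configuration.

Step 9
Reactants: 15 prop-2-yn-1-ol
Product: 17 (2Z)-3-iodo-2-methylprop-2-en-1-ol, via vinylmagnesium chelate 16 (not isolated)
Conditions: MeMgBr (2.5 equiv), CuI (10 mol%), THF, −10 °C to rt; then I2, THF, −78 °C to 0 °C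
Reagents that add atoms: methylmagnesium bromide, C[Mg]Br; iodine, II
Why: Copper-catalysed anti-carbomagnesiation of the propargylic alkoxide places methyl on C2 and magnesium on C3 cis to the CH2O group within a five-membered chelate, and iodinolysis with retention gives the Z-vinyl iodide.

Step 10
Reactants: 17 (2Z)-3-iodo-2-methylprop-2-en-1-ol
Product: 18 (1Z)-3-bromo-1-iodo-2-methylprop-1-ene
Conditions: CBr4, PPh3, CH2Cl2, 0 °C
Reagents that add atoms: carbon tetrabromide, BrC(Br)(Br)Br
Why: Appel bromination converts the primary allylic alcohol into the bromide under neutral conditions without allylic transposition or loss of the Z-vinyl iodide geometry.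

Step 11
Reactants: 14 4-hydroxy-3-[(2E,5S,6E)-5-hydroxy-3,7,11-trimethyldodeca-2,6,10-trien-1-yl]-2H-chromen-2-one; 18 (1Z)-3-bromo-1-iodo-2-methylprop-1-ene
Product: 20 4-hydroxy-3-[(2E,5S,6E)-5-{[(2Z)-3-iodo-2-methylprop-2-en-1-yl]oxy}-3,7,11-trimethyldodeca-2,6,10-trien-1-yl]-2H-chromen-2-one, via disodium salt 19 (not isolated)
Conditions: NaH (2.2 equiv), THF–DMF, 0 °C; then 18 (1.0 equiv), 0 °C; 1 M HCl to pH 4 at 0 °C
Reagents that add atoms: none
Why: In this Williamson ether synthesis on the dianion the secondary alkoxide is far more basic and nucleophilic than the delocalised coumarin-4-olate, so one equivalent of the reactive allylic bromide should alkylate the C5 oxygen by SN2 substitution, with no bond to the stereocentre broken and the vinyl iodide untouched.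

Step 12
Reactants: 6 4-hydroxy-3-[(2E,6E)-3,7-dimethylnona-2,6,8-trien-1-yl]-2H-chromen-2-one; 20 4-hydroxy-3-[(2E,5S,6E)-5-{[(2Z)-3-iodo-2-methylprop-2-en-1-yl]oxy}-3,7,11-trimethyldodeca-2,6,10-trien-1-yl]-2H-chromen-2-one
Product: 22 3-[(2E,5S,6E)-5-{[(2Z,6E,10E)-12-(4-hydroxy-2-oxo-2H-chromen-3-yl)-2,6,10-trimethyldodeca-2,6,10-trien-1-yl]oxy}-3,7,11-trimethyldodeca-2,6,10-trien-1-yl]-4-hydroxy-2H-chromen-2-one (CNP0109195.1), via bis-borylated intermediate 21 (not isolated)
Conditions: 6, 9-BBN (2.3 equiv), THF, 0 °C to rt; then degassed 3 M aq. Cs2CO3, 20, PdCl2(dppf) (10 mol%), AsPh3 (10 mol%), DMF, rt, dark; aq. citric acid to pH 4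
Reagents that add atoms: none
Why: 9-BBN first converts the acidic enol O–H of 6 into an O–B bond (H2 is lost) and then hydroborates only the monosubstituted C8'=C9' end of the diene, boron going to C9', because the trisubstituted alkenes are too hindered for this reagent. Zerovalent palladium then inserts into the C–I bond of 20 with retention, the base-activated borate of 21 transfers its primary alkyl group (C9') to palladium, and reductive elimination forms the C9'–C10' C(sp3)–C(sp2) bond. The closest known reaction type is the B-alkyl Suzuki–Miyaura coupling of a 9-BBN alkylborane with a vinyl iodide. No ring is closed and no stereocentre is created; the Z geometry of C10'=C11' is inherited stereospecifically from 20, and the remote C5 stereocentre is untouched. The step needs chemoselective hydroboration (secured by the steric bias of 9-BBN for the terminal vinyl group), oxidative addition at a single site (the vinyl iodide is the only carbon–halogen bond, and the ether oxygen is γ to palladium and cannot β-eliminate), and tolerance of both enols, which under aqueous Cs2CO3 are spectator coumarin-4-olate anions re-protonated on work-up.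

**Compound list**

1 | geranyl acetate, (2E)-3,7-dimethylocta-2,6-dien-1-yl acetate | CC(C)=CCC/C(C)=C/COC(C)=O | starting material
2 | (2E,6E)-8-hydroxy-3,7-dimethylocta-2,6-dien-1-yl acetate | OC/C(C)=C/CC/C(C)=C/COC(C)=O | intermediate
3 | (2E,6E)-3,7-dimethyl-8-oxoocta-2,6-dien-1-yl acetate | O=C/C(C)=C/CC/C(C)=C/COC(C)=O | intermediate
4 | (2E,6E)-3,7-dimethylnona-2,6,8-trien-1-yl acetate | C=C/C(C)=C/CC/C(C)=C/COC(C)=O | intermediate
5 | 4-hydroxycoumarin (4-hydroxy-2H-chromen-2-one) | O=c1cc(O)c2ccccc2o1 | starting material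
6 | 4-hydroxy-3-[(2E,6E)-3,7-dimethylnona-2,6,8-trien-1-yl]-2H-chromen-2-one (fragment 2) | C=C/C(C)=C/CC/C(C)=C/Cc1c(O)c2ccccc2oc1=O | intermediate
7 | methyl 3-methylbut-2-enoate | CC(C)=CC(=O)OC | starting material
8 | lithium 1-methoxy-3-methylbuta-1,3-dien-1-olate | [Li+].C=C(C)C=C([O-])OC | intermediate
9 | tert-butyl[(1-methoxy-3-methylbuta-1,3-dien-1-yl)oxy]dimethylsilane (ketene acetal geometry not defined, inconsequential) | C=C(C)C=C(OC)O[Si](C)(C)C(C)(C)C | intermediate
10 | geranial, (2E)-3,7-dimethylocta-2,6-dienal | CC(C)=CCC/C(C)=C/C=O | starting material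
11 | methyl (2E,5S,6E)-5-hydroxy-3,7,11-trimethyldodeca-2,6,10-trienoate | CC(C)=CCC/C(C)=C/[C@H](C/C(C)=C/C(=O)OC)O | intermediate
12 | (2E,5S,6E)-3,7,11-trimethyldodeca-2,6,10-triene-1,5-diol | CC(C)=CCC/C(C)=C/[C@H](C/C(C)=C/CO)O | intermediate
13 | (2E,5S,6E)-5-hydroxy-3,7,11-trimethyldodeca-2,6,10-trien-1-yl methyl carbonate | CC(C)=CCC/C(C)=C/[C@H](C/C(C)=C/COC(=O)OC)O | intermediate
14 | 4-hydroxy-3-[(2E,5S,6E)-5-hydroxy-3,7,11-trimethyldodeca-2,6,10-trien-1-yl]-2H-chromen-2-one | CC(C)=CCC/C(C)=C/[C@H](C/C(C)=C/Cc1c(O)c2ccccc2oc1=O)O | intermediate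
15 | prop-2-yn-1-ol | C#CCO | starting material
16 | bromo[(1Z)-3-(bromomagnesiooxy)-2-methylprop-1-en-1-yl]magnesium | Br[Mg]/C=C(/C)CO[Mg]Br | intermediate
17 | (2Z)-3-iodo-2-methylprop-2-en-1-ol | OC/C(C)=C\I | intermediate
18 | (1Z)-3-bromo-1-iodo-2-methylprop-1-ene | BrC/C(C)=C\I | intermediate
19 | disodium salt of 14 (C5 alkoxide and coumarin-4-olate) | [Na+].[Na+].CC(C)=CCC/C(C)=C/[C@H](C/C(C)=C/Cc1c([O-])c2ccccc2oc1=O)[O-] | intermediate
20 | 4-hydroxy-3-[(2E,5S,6E)-5-{[(2Z)-3-iodo-2-methylprop-2-en-1-yl]oxy}-3,7,11-trimethyldodeca-2,6,10-trien-1-yl]-2H-chromen-2-one (fragment 1) | CC(C)=CCC/C(C)=C/[C@H](C/C(C)=C/Cc1c(O)c2ccccc2oc1=O)OC/C(C)=C\I | intermediate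
21 | 6 carrying a 9-borabicyclo[3.3.1]nonan-9-yl group on C9' and a second one on the enol oxygen | B1(CC/C(C)=C/CC/C(C)=C/Cc2c(OB3C4CCCC3CCC4)c3ccccc3oc2=O)C2CCCC1CCC2 | intermediate
22 | 3-[(2E,5S,6E)-5-{[(2Z,6E,10E)-12-(4-hydroxy-2-oxo-2H-chromen-3-yl)-2,6,10-trimethyldodeca-2,6,10-trien-1-yl]oxy}-3,7,11-trimethyldodeca-2,6,10-trien-1-yl]-4-hydroxy-2H-chromen-2-one | CC(C)=CCC/C(C)=C/[C@H](C/C(C)=C/Cc1c(O)c2ccccc2oc1=O)OC/C(C)=C\CC/C(C)=C/CC/C(C)=C/Cc1c(O)c2ccccc2oc1=O | target

**Totals.** Total step count: 12. Longest linear sequence: 7 steps (steps 4, 5, 6, 7, 8, 11, 12).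

**Steps most likely to fail**

Step 12. The risk is that the acidic enols consume borane and slow the alkyl transfer from boron to palladium, so that the vinyl iodide is lost instead by protodehalogenation, Z-to-E isomerisation or intramolecular Heck reaction onto C6=C7. The fallback sets out from 6 and 20 and comes back at 22. Both enols are masked first with SEMCl and i-Pr2NEt in CH2Cl2, giving the 4-O-[2-(trimethylsilyl)ethoxy]methyl ether of 6 F1 and the 4-O-[2-(trimethylsilyl)ethoxy]methyl ether of 20 F2. F1 is hydroborated with 9-BBN (1.2 equiv) to the B-alkyl-9-BBN derivative of F1 F3. F3 is coupled with F2 under the same PdCl2(dppf)/AsPh3/Cs2CO3 conditions to the bis-SEM ether of 22 F4. TBAF in THF then releases both enols to give 22.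

Step 11. The risk is poor site selectivity in the alkylation of the dianion (attack at C3 or O4 of the coumarin-4-olate) or anionic oxy-Cope rearrangement of the 3-oxido-1,5-diene C7=C6–C5(O−)–C4–C3=C2 before the alkoxide is allylated. The fallback sets out from 14 and comes back at 20. The enol is masked chemoselectively with SEMCl (1.05 equiv) and i-Pr2NEt at 0 °C, the ammonium enolate reacting much faster than the secondary alcohol, to give the 4-O-[2-(trimethylsilyl)ethoxy]methyl ether of 14 F5. Its single hydroxyl is then allylated with 18 using NaH (1.1 equiv) at 0 °C, or Ag2O without a free alkoxide if rearrangement persists, to give the SEM ether of 20 F2. TBAF in THF returns 20; alternatively F2 is taken directly into the fallback of step 12.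

Step 5. The risk is insufficient facial selectivity or low conversion with the β,β-disubstituted enal, and competing α-attack of the dienolate. The fallback sets out from 9 and 10 and comes back at 11. A BF3·OEt2-promoted vinylogous Mukaiyama aldol addition (CH2Cl2, −78 °C) gives racemic methyl (2E,6E)-5-hydroxy-3,7,11-trimethyldodeca-2,6,10-trienoate F6. Dess–Martin periodinane buffered with NaHCO3 oxidises it to methyl (2E,6E)-3,7,11-trimethyl-5-oxododeca-2,6,10-trienoate F7. CBS reduction with the (R)-methyl oxazaborolidine and catecholborane in toluene at −78 °C, the alkenyl group acting as the large substituent, should give 11 with the 5S configuration.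

**Further compounds**

F1 | step 12 | 3-[(2E,6E)-3,7-dimethylnona-2,6,8-trien-1-yl]-4-{[2-(trimethylsilyl)ethoxy]methoxy}-2H-chromen-2-one | C=C/C(C)=C/CC/C(C)=C/Cc1c(OCOCC[Si](C)(C)C)c2ccccc2oc1=O
F2 | step 12 | 3-[(2E,5S,6E)-5-{[(2Z)-3-iodo-2-methylprop-2-en-1-yl]oxy}-3,7,11-trimethyldodeca-2,6,10-trien-1-yl]-4-{[2-(trimethylsilyl)ethoxy]methoxy}-2H-chromen-2-one | CC(C)=CCC/C(C)=C/[C@H](C/C(C)=C/Cc1c(OCOCC[Si](C)(C)C)c2ccccc2oc1=O)OC/C(C)=C\I
F3 | step 12 | 3-[(2E,6E)-9-(9-borabicyclo[3.3.1]nonan-9-yl)-3,7-dimethylnona-2,6-dien-1-yl]-4-{[2-(trimethylsilyl)ethoxy]methoxy}-2H-chromen-2-one | B1(CC/C(C)=C/CC/C(C)=C/Cc2c(OCOCC[Si](C)(C)C)c3ccccc3oc2=O)C2CCCC1CCC2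
F4 | step 12 | bis{[2-(trimethylsilyl)ethoxy]methyl} ether of 22 at both coumarin 4-oxygens | CC(C)=CCC/C(C)=C/[C@H](C/C(C)=C/Cc1c(OCOCC[Si](C)(C)C)c2ccccc2oc1=O)OC/C(C)=C\CC/C(C)=C/CC/C(C)=C/Cc1c(OCOCC[Si](C)(C)C)c2ccccc2oc1=O
F5 | step 11 | 3-[(2E,5S,6E)-5-hydroxy-3,7,11-trimethyldodeca-2,6,10-trien-1-yl]-4-{[2-(trimethylsilyl)ethoxy]methoxy}-2H-chromen-2-one | CC(C)=CCC/C(C)=C/[C@H](C/C(C)=C/Cc1c(OCOCC[Si](C)(C)C)c2ccccc2oc1=O)O
F6 | step 5 | racemic methyl (2E,6E)-5-hydroxy-3,7,11-trimethyldodeca-2,6,10-trienoate | CC(C)=CCC/C(C)=C/C(O)C/C(C)=C/C(=O)OC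
F7 | step 5 | methyl (2E,6E)-3,7,11-trimethyl-5-oxododeca-2,6,10-trienoate | CC(C)=CCC/C(C)=C/C(=O)C/C(C)=C/C(=O)OC
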